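The numbers in the tables are calculated from invented constants, and the scatter is random.

- the flasks put in order of amount of links, in percent of the first end groups charged, best first, at 50 h (theta / gamma / beta / eta / alpha)
- the amount of links, in percent of the first end groups charged of the flask you put first, at 50 h
- the amount of links, in percent of the first end groups charged of the flask you put last, at 50 h

Time is what the blue run shows and temperature is not, so I asked where that run was heading by its last reading. Over its last 5.00 h the links rose by 3 percentage points, too near the scatter of 2 points to tell a stop from a slow climb.

| flask | first end groups | third end groups | solid second end groups | temperature | remark | time |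
|---|---|---|---|---|---|---|
| blue | 0.055 M | 5 mM | 0.050 M | 100 °C | run made earlier |  |
| theta | 0.050 M | 5.00 mM | 0.0500 M | 100 °C |  | 50 h |
| gamma | 0.15 M | 15.0 mM | 0.200 M | 100 °C |  | 50 h |
| beta | 0.030 M | 5.00 mM | 0.100 M | 100 °C |  | 50 h |
| eta | 0.050 M | 5.00 mM | 0.100 M | 70 °C |  | 50 h |
| alpha | 0.050 M | 1.50 mM | 0.0120 M | 60 °C |  | 50 h |

blue run (percent of the first end groups charged)

| time / h | links / % | first end groups / % |
|---|---|---|
| 2.00 | 1 | 97 |
| 6.00 | 19 | 84 |
| 10.0 | 23 | 77 |
| 15.0 | 27 | 69 |
| 25.0 | 39 | 59 |
| 30.0 | 42 | 56 |

(standard deviation of a reading: 2 percentage points)

- at the start none of the solid second end groups is in solution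
- the earlier runs do not show what temperature does; that part of a forecast is a guess

At 30.0 h the links reading gives 27.9 M⁻¹ for the link quotient, c(links) divided by c(first end groups) and by c(second end groups). This is the reaction quotient of the step to links, with c(second end groups) reckoned as the charge less the links. The first end groups column, reading what has gone from it as links, is a second way and gives 30.5 M⁻¹. The two columns leave 2 points of the charge between them, about one scatter, so their gap is no more than the readings allow.

Both ways share a weakness. The reading at 25.0 h gives 23.2 M⁻¹, which is lower than 27.9 M⁻¹, so the run may still have been climbing. Any solid not yet dissolved would also make the true c(second end groups) smaller. I therefore took 27.9 M⁻¹ as a low mark.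

Held at that mark, with the solid counted as dissolved, my reckoning gave theta 43.9 % and gamma 72.0 %. It gave alpha 13.1 %, this last at the temperature of the blue run, since what 60 °C does is a guess.

The forecast, holding that the curve “fits second order”, gave gamma > beta > theta > eta > alpha, with 96 % for the first flask and 2 % for the last. My reckoning differs: it stops gamma at 72.0 % and puts alpha at 13.1 %.

The flasks gave eta > beta > theta > gamma > alpha, with 57.8 % for the first and 17.3 % for the last.

    first end groups + second end groups ⇌ links (K = 33.0 M⁻¹, k = 39.0 M⁻¹ h⁻¹, Ea = 68.0 kJ mol⁻¹, ΔH = −17.0 kJ mol⁻¹)
    second end groups + third end groups → links of the second sort (k = 4.30 M⁻¹ h⁻¹, Ea = 95.0 kJ mol⁻¹)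
    solid second end groups ⇌ second end groups, rate k3*(cs3 - [second end groups]) while solid is left; crystals form when [second end groups] > cs3 (solubility = 29.0 mM, k = 0.100 h⁻¹)
    (constants at 100 °C)

Gamma at 50.0 h held 0.0195 M of dissolved second end groups, with 54.3 % of its solid second end groups undissolved, and my 72.0 % had counted that solid as dissolved. With that dissolved amount in the reckoning, my 27.9 M⁻¹ gives gamma 35.2 % of links, and the flask held 39.0 %. Alpha, at 60 °C with 0 % of its solid left, stood at a link quotient of 63.7 M⁻¹ from its simulated amounts. I put that value into the same reckoning for the neighbour of alpha charged with 0.048 M of solid second end groups, and it gave 56.0 %. That flask held 55.6 % of links at 50.0 h.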